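**Retrosynthetic overview**
- The strategy rests on one feature of the 2H-chromene: benzene carbon C4a is ortho to O1 and para to the C7 oxygen. A terminal alkyne (future C3≡C4) hung on the O1–C2 ether can therefore be attacked by C4a, forming C4–C4a and closing the pyran ring without touching the C2 quaternary centre.
- Target ⇒ bis-MOM chromene (removal of two MOM ethers) ⇒ aryl 1,1-disubstituted propargyl ether carrying the ferulate ester (gold-catalysed 6-endo hydroarylation). The pyran ring is the only ring made and it is made last; both benzene rings are bought.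
- Propargyl ether precursor ⇒ primary alcohol + 4-O-MOM-ferulic acid (ester C–O bond).
- Aryl ether O1–C8a ⇒ tertiary propargylic alkoxide + 4-fluoro-2-(methoxymethoxy)benzonitrile by SNAr. The nitrile stands in for the acetyl group, because a methyl ketone would be enolised by the hindered alkoxide; MeMgBr converts it to the ketone afterwards.
- Tertiary propargylic alcohol ⇒ (R)-2-methylglycidol: oxidation, Ohira–Bestmann alkynylation, then opening of the epoxide at CH2 by 4-methoxybenzyl oxide.

Key step: step 10

Remark: commercial (R)-2-methylglycidol is taken as enantiopure. No bond to its quaternary carbon is made or broken in the route, so that carbon becomes C2 of the target with the R descriptor; the descriptor reads S only in the aldehyde, through a change of substituent priorities.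

**Route**

Step 1
Reactants: 1 (R)-2-methylglycidol
Product: 2 (S)-2-methyloxirane-2-carbaldehyde
Conditions: TEMPO (0.1 equiv), PhI(OAc)2 (1.1 equiv), CH2Cl2, 0 °C → rt; crude solution carried on
Reagents that add atoms: none
Why: TEMPO/PhI(OAc)2 oxidation (oxoammonium-mediated) should take the primary alcohol to the aldehyde without over-oxidation and leave the epoxide alone, and the quaternary stereocentre, which has no α-hydrogen, cannot epimerise (its descriptor becomes S only because CHO outranks the ring CH2).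

Step 2
Reactants: 2 (S)-2-methyloxirane-2-carbaldehyde
Product: 3 (R)-2-ethynyl-2-methyloxirane
Conditions: dimethyl (1-diazo-2-oxopropyl)phosphonate (1.3 equiv), K2CO3 (3 equiv), MeOH, 0 °C → rt; kept as an ethereal solution (volatile)
Reagents that add atoms: dimethyl (1-diazo-2-oxopropyl)phosphonate, CC(=O)C(=[N+]=[N-])P(=O)(OC)OC
Why: Ohira–Bestmann (Seyferth–Gilbert) homologation, in which methanolysis of the reagent gives dimethyl (diazomethyl)phosphonate whose anion converts the aldehyde through a diazoalkene and an alkylidene carbene (1,2-hydride shift) into the terminal alkyne under conditions mild enough for a 2,2-disubstituted epoxide, with no stereocentre touched.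

Step 3
Reactants: 3 (R)-2-ethynyl-2-methyloxirane
Product: 4 (2R)-1-[(4-methoxyphenyl)methoxy]-2-methylbut-3-yn-2-ol
Conditions: 4-MeOC6H4CH2OH (3 equiv), NaH (0.2 equiv), DMF, sealed vessel, 60 °C
Reagents that add atoms: 4-methoxybenzyl alcohol, COc1ccc(CO)cc1
Why: Alkoxide-catalysed SN2 epoxide opening, in which the 4-methoxybenzyl oxide attacks the unsubstituted ring CH2 (the quaternary carbon is inaccessible), the tertiary alkoxide formed is reprotonated by the excess alcohol to carry the chain, and the C–O bond at the stereocentre is not broken, so the configuration is retained.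

Step 4
Reactants: 5 4-fluoro-2-hydroxybenzonitrile
Product: 6 4-fluoro-2-(methoxymethoxy)benzonitrile
Conditions: MOMCl (1.3 equiv), i-Pr2NEt, CH2Cl2, 0 °C → rt
Reagents that add atoms: chloromethyl methyl ether, COCCl
Why: Williamson-type O-alkylation of the acidic cyanophenol with MOMCl masks the phenol, which would otherwise be deprotonated and switch off the ring in the following SNAr.

Step 5
Reactants: 4 (2R)-1-[(4-methoxyphenyl)methoxy]-2-methylbut-3-yn-2-ol; 6 4-fluoro-2-(methoxymethoxy)benzonitrile
Product: 7 4-{[(2R)-1-[(4-methoxyphenyl)methoxy]-2-methylbut-3-yn-2-yl]oxy}-2-(methoxymethoxy)benzonitrile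
Conditions: NaH (1.05 equiv), DMF, 0 °C; then 6 (1.1 equiv), 0 °C → rt
Reagents that add atoms: none
Why: Nucleophilic aromatic substitution (SNAr, addition–elimination), in which the sodium tertiary alkoxide adds at C–F para to the nitrile, which stabilises the Meisenheimer intermediate and, unlike an acetyl group, offers no acidic hydrogen to quench the hindered alkoxide, and because the alkoxide oxygen is retained the stereocentre keeps its configuration.

Step 6
Reactants: 7 4-{[(2R)-1-[(4-methoxyphenyl)methoxy]-2-methylbut-3-yn-2-yl]oxy}-2-(methoxymethoxy)benzonitrile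
Product: 9 1-[4-{[(2R)-1-[(4-methoxyphenyl)methoxy]-2-methylbut-3-yn-2-yl]oxy}-2-(methoxymethoxy)phenyl]ethan-1-one, via N-H ketimine 8 (not isolated)
Conditions: MeMgBr (3.5 equiv), THF, 0 → 60 °C; then 1 M aq. HCl, 0 °C, 20 min
Reagents that add atoms: methylmagnesium bromide, C[Mg]Br; water, O
Why: Grignard addition to a nitrile, in which one equivalent of MeMgBr is spent on the alkyne C–H and a second adds to the nitrile (assisted by chelation to the ortho MOM oxygen) to give an N-magnesio ketimine that resists further addition and should be hydrolysed by cold dilute acid to the methyl ketone faster than the MOM or PMB ethers are cleaved.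

Step 7
Reactants: 9 1-[4-{[(2R)-1-[(4-methoxyphenyl)methoxy]-2-methylbut-3-yn-2-yl]oxy}-2-(methoxymethoxy)phenyl]ethan-1-one
Product: 10 1-[4-{[(2R)-1-hydroxy-2-methylbut-3-yn-2-yl]oxy}-2-(methoxymethoxy)phenyl]ethan-1-one
Conditions: DDQ (1.5 equiv), CH2Cl2/pH 7 buffer (10:1), 0 °C → rt
Reagents that add atoms: none
Why: Oxidative cleavage of the 4-methoxybenzyl ether with DDQ (benzylic hydride abstraction, then hydrolysis of the oxocarbenium ion) is selective for the electron-rich PMB ring and should leave the alkyne, the ketone, the MOM ether and the acceptor-substituted aryl ether untouched.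

Step 8
Reactants: 11 ferulic acid
Product: 13 (2E)-3-[3-methoxy-4-(methoxymethoxy)phenyl]prop-2-enoic acid, via methoxymethyl ester 12 (not isolated)
Conditions: MOMCl (2.4 equiv), i-Pr2NEt, CH2Cl2, 0 °C → rt; then LiOH, THF/H2O, rt; cold 1 M HCl to pH 4
Reagents that add atoms: chloromethyl methyl ether, COCCl; lithium hydroxide, [Li+].[OH-]
Why: MOMCl alkylates both the phenol and the carboxylate, and saponification (acyl substitution by hydroxide) then removes only the labile methoxymethyl ester, leaving the aryl MOM ether and the E alkene intact.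

Step 9
Reactants: 10 1-[4-{[(2R)-1-hydroxy-2-methylbut-3-yn-2-yl]oxy}-2-(methoxymethoxy)phenyl]ethan-1-one; 13 (2E)-3-[3-methoxy-4-(methoxymethoxy)phenyl]prop-2-enoic acid
Product: 14 (2R)-2-[4-acetyl-3-(methoxymethoxy)phenoxy]-2-methylbut-3-yn-1-yl (2E)-3-[3-methoxy-4-(methoxymethoxy)phenyl]prop-2-enoate
Conditions: DCC (1.3 equiv), DMAP (0.2 equiv), CH2Cl2, 0 °C → rt
Reagents that add atoms: none
Why: Steglich esterification, in which DCC activates acid 13 as the O-acylisourea and DMAP relays the acyl group as an acylpyridinium ion to the neopentyl-type primary alcohol, while the absence of strong base avoids a Smiles-type O-to-O aryl shift.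

Step 10
Reactants: 14 (2R)-2-[4-acetyl-3-(methoxymethoxy)phenoxy]-2-methylbut-3-yn-1-yl (2E)-3-[3-methoxy-4-(methoxymethoxy)phenyl]prop-2-enoate
Product: 15 [(2R)-6-acetyl-7-(methoxymethoxy)-2-methyl-2H-chromen-2-yl]methyl (2E)-3-[3-methoxy-4-(methoxymethoxy)phenyl]prop-2-enoate
Conditions: Ph3PAuNTf2 (5 mol %), CH2Cl2, 4 Å molecular sieves, rt → 40 °C
Reagents that add atoms: none
Why: Ph3PAuNTf2 supplies cationic monovalent gold that binds the terminal alkyne as a π-complex; benzene carbon C4a attacks the distal alkyne carbon (C4) anti to gold in a Friedel–Crafts-type step, and rearomatisation followed by protodeauration of the vinylgold leaves the C3=C4 double bond. The closest known reaction is the gold-catalysed intramolecular hydroarylation of aryl propargyl ethers, 1,1-disubstituted ones included, to 2H-chromenes. The pyran ring closes in a 6-endo-dig mode through the new C4–C4a bond. No stereocentre is created: the C2 quaternary centre is a spectator whose bonds to O1, CH3, CH2O and C3 are untouched, and ionisation of C2–O1 is disfavoured by the electron-withdrawing acyloxymethyl group, so the R configuration is carried through. The step needs regioselectivity between the two carbons ortho to O1: C4a is para to the C7 OMOM oxygen and has a free flank, whereas C8 is wedged between O1 and the OMOM group, and the acetyl group is meta to both and does not discriminate, so attack at C4a (linear chromene) should dominate. It also needs chemoselectivity for the alkyne, which the homopropargylic position of the ester (no productive acyloxy shift) and the exclusion of water by molecular sieves should secure.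

Step 11
Reactants: 15 [(2R)-6-acetyl-7-(methoxymethoxy)-2-methyl-2H-chromen-2-yl]methyl (2E)-3-[3-methoxy-4-(methoxymethoxy)phenyl]prop-2-enoate
Product: 16 [(2R)-6-acetyl-7-hydroxy-2-methyl-2H-chromen-2-yl]methyl (2E)-3-(4-hydroxy-3-methoxyphenyl)prop-2-enoate
Conditions: 3 M aq. HCl, THF/i-PrOH (1:1), rt → 40 °C
Reagents that add atoms: none
Why: Acid-catalysed hydrolysis of the two aryl methoxymethyl acetals (the C7 one assisted by the neighbouring acetyl group) in a non-transesterifying medium should free both phenols, while the 2,2-disubstituted chromene, the primary cinnamate ester and the C2 stereocentre tolerate dilute acid at this temperature.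

**Compound list**
1 | (R)-2-methylglycidol | OC[C@]1(C)CO1 | starting material
2 | (S)-2-methyloxirane-2-carbaldehyde | O=C[C@]1(C)CO1 | intermediate
3 | (R)-2-ethynyl-2-methyloxirane | C#C[C@]1(C)CO1 | intermediate
4 | (2R)-1-[(4-methoxyphenyl)methoxy]-2-methylbut-3-yn-2-ol | C#C[C@](O)(C)COCc1ccc(OC)cc1 | intermediate
5 | 4-fluoro-2-hydroxybenzonitrile | N#Cc1ccc(F)cc1O | starting material
6 | 4-fluoro-2-(methoxymethoxy)benzonitrile | COCOc1cc(F)ccc1C#N | intermediate
7 | 4-{[(2R)-1-[(4-methoxyphenyl)methoxy]-2-methylbut-3-yn-2-yl]oxy}-2-(methoxymethoxy)benzonitrile | C#C[C@](C)(COCc1ccc(OC)cc1)Oc1ccc(C#N)c(OCOC)c1 | intermediate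
8 | 1-[4-{[(2R)-1-[(4-methoxyphenyl)methoxy]-2-methylbut-3-yn-2-yl]oxy}-2-(methoxymethoxy)phenyl]ethan-1-imine (N-H ketimine, not isolated) | C#C[C@](C)(COCc1ccc(OC)cc1)Oc1ccc(C(C)=N)c(OCOC)c1 | intermediate
9 | 1-[4-{[(2R)-1-[(4-methoxyphenyl)methoxy]-2-methylbut-3-yn-2-yl]oxy}-2-(methoxymethoxy)phenyl]ethan-1-one | C#C[C@](C)(COCc1ccc(OC)cc1)Oc1ccc(C(C)=O)c(OCOC)c1 | intermediate
10 | 1-[4-{[(2R)-1-hydroxy-2-methylbut-3-yn-2-yl]oxy}-2-(methoxymethoxy)phenyl]ethan-1-one | C#C[C@](C)(CO)Oc1ccc(C(C)=O)c(OCOC)c1 | intermediate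
11 | ferulic acid | COc1cc(/C=C/C(=O)O)ccc1O | starting material
12 | methoxymethyl (2E)-3-[3-methoxy-4-(methoxymethoxy)phenyl]prop-2-enoate (not isolated) | COCOC(=O)/C=C/c1ccc(OCOC)c(OC)c1 | intermediate
13 | (2E)-3-[3-methoxy-4-(methoxymethoxy)phenyl]prop-2-enoic acid | COCOc1ccc(/C=C/C(=O)O)cc1OC | intermediate
14 | (2R)-2-[4-acetyl-3-(methoxymethoxy)phenoxy]-2-methylbut-3-yn-1-yl (2E)-3-[3-methoxy-4-(methoxymethoxy)phenyl]prop-2-enoate | COCOc1ccc(/C=C/C(=O)OC[C@@](C)(C#C)Oc2ccc(C(C)=O)c(OCOC)c2)cc1OC | intermediate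
15 | [(2R)-6-acetyl-7-(methoxymethoxy)-2-methyl-2H-chromen-2-yl]methyl (2E)-3-[3-methoxy-4-(methoxymethoxy)phenyl]prop-2-enoate | COCOc1ccc(/C=C/C(=O)OC[C@@]2(C)C=Cc3cc(C(C)=O)c(OCOC)cc3O2)cc1OC | intermediate
16 | [(2R)-6-acetyl-7-hydroxy-2-methyl-2H-chromen-2-yl]methyl (2E)-3-(4-hydroxy-3-methoxyphenyl)prop-2-enoate | COc1cc(/C=C/C(=O)OC[C@@]2(C)C=Cc3cc(C(C)=O)c(O)cc3O2)ccc1O | target

**Step count and risks**

Total steps: 11. Longest linear sequence: 9 steps (steps 1, 2, 3, 5, 6, 7, 9, 10, 11, from (R)-2-methylglycidol).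

Most likely to fail, step 10. The ring closure may be slow or unselective: the acetyl group lowers the nucleophilicity of the ring, attack may divide between C4a and C8, traces of water may hydrate the gold-bound alkyne, and the ester carbonyl may compete for it. The fallback sets out from 4 and 5 and comes back at 15. It builds the pyran ring the other way round, C4–C4a by cross-coupling and O1–C8a by intramolecular SNAr, so that a halogen fixes the regiochemistry and the C2–O bond is again never broken.
- NBS bromination of 5 para to the hydroxyl should give 5-bromo-4-fluoro-2-hydroxybenzonitrile F1, and MOMCl/i-Pr2NEt then gives 5-bromo-4-fluoro-2-(methoxymethoxy)benzonitrile F2.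
- Sonogashira coupling of F2 with the terminal alkyne of 4 (PdCl2(PPh3)2, CuI, Et3N, 60 °C) gives 4-fluoro-5-[(3R)-3-hydroxy-4-[(4-methoxyphenyl)methoxy]-3-methylbut-1-yn-1-yl]-2-(methoxymethoxy)benzonitrile F3.
- Semi-hydrogenation (H2, Pd/CaCO3 poisoned with Pb(OAc)2, quinoline) gives the Z-alkene 4-fluoro-5-[(1Z,3R)-3-hydroxy-4-[(4-methoxyphenyl)methoxy]-3-methylbut-1-en-1-yl]-2-(methoxymethoxy)benzonitrile F4.
- The tertiary alkoxide of F4 (NaH, DMF) displaces the neighbouring fluoride para to the nitrile and closes the six-membered ring to (2R)-2-{[(4-methoxyphenyl)methoxy]methyl}-7-(methoxymethoxy)-2-methyl-2H-chromene-6-carbonitrile F5.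
- MeMgBr and cold dilute HCl give, through the N-H ketimine 1-[(2R)-2-{[(4-methoxyphenyl)methoxy]methyl}-7-(methoxymethoxy)-2-methyl-2H-chromen-6-yl]ethan-1-imine F6, the ketone 1-[(2R)-2-{[(4-methoxyphenyl)methoxy]methyl}-7-(methoxymethoxy)-2-methyl-2H-chromen-6-yl]ethan-1-one F7.
- DDQ frees 1-[(2R)-2-(hydroxymethyl)-7-(methoxymethoxy)-2-methyl-2H-chromen-6-yl]ethan-1-one F8, and DCC/DMAP esterification of F8 with 13 gives 15.

Second, step 2. Material may be lost because aldehyde 2 and alkyne 3 are small, volatile and water-miscible, and the epoxide may be opened by methanol under the basic alkynylation conditions. The fallback sets out from 1 and comes back at 4; it opens the epoxide first so that every intermediate is non-volatile.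
- Slow addition of 1 to sodium 4-methoxybenzyl oxide in excess 4-methoxybenzyl alcohol (NaH, DMF, 60 °C) should open the ring CH2 to (2R)-3-[(4-methoxyphenyl)methoxy]-2-methylpropane-1,2-diol F9. A Payne shift of 1 is degenerate and returns the same enantiomer, so it cannot erode the configuration.
- Parikh–Doering oxidation (SO3·pyridine, DMSO, i-Pr2NEt) of the primary hydroxyl gives (2S)-2-hydroxy-3-[(4-methoxyphenyl)methoxy]-2-methylpropanal F10.
- The Ohira–Bestmann reagent (K2CO3, MeOH) converts F10 into 4.

Third, step 6. Addition to a nitrile deactivated by two oxygen donors may stall, or the ortho MOM ether may be lost during acidic hydrolysis of the ketimine. The fallback sets out from 7 and comes back at 9; it passes through the aldehyde oxidation level, where no forcing addition and no acidic hydrolysis are needed.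
- i-Bu2AlH (toluene, −78 °C) with a potassium sodium tartrate work-up gives, through the aldimine 1-[4-{[(2R)-1-[(4-methoxyphenyl)methoxy]-2-methylbut-3-yn-2-yl]oxy}-2-(methoxymethoxy)phenyl]methanimine F11, the aldehyde 4-{[(2R)-1-[(4-methoxyphenyl)methoxy]-2-methylbut-3-yn-2-yl]oxy}-2-(methoxymethoxy)benzaldehyde F12.
- MeMgBr at −78 °C gives 1-[4-{[(2R)-1-[(4-methoxyphenyl)methoxy]-2-methylbut-3-yn-2-yl]oxy}-2-(methoxymethoxy)phenyl]ethan-1-ol F13 as two carbinol epimers, which is of no consequence.
- Dess–Martin periodinane oxidises F13 to 9.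

**Further compounds**
F1 | step 10 | 5-bromo-4-fluoro-2-hydroxybenzonitrile | N#Cc1cc(Br)c(F)cc1O
F2 | step 10 | 5-bromo-4-fluoro-2-(methoxymethoxy)benzonitrile | COCOc1cc(F)c(Br)cc1C#N
F3 | step 10 | 4-fluoro-5-[(3R)-3-hydroxy-4-[(4-methoxyphenyl)methoxy]-3-methylbut-1-yn-1-yl]-2-(methoxymethoxy)benzonitrile | COCOc1cc(F)c(C#C[C@](O)(C)COCc2ccc(OC)cc2)cc1C#N
F4 | step 10 | 4-fluoro-5-[(1Z,3R)-3-hydroxy-4-[(4-methoxyphenyl)methoxy]-3-methylbut-1-en-1-yl]-2-(methoxymethoxy)benzonitrile | COCOc1cc(F)c(/C=C\[C@](O)(C)COCc2ccc(OC)cc2)cc1C#N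
F5 | step 10 | (2R)-2-{[(4-methoxyphenyl)methoxy]methyl}-7-(methoxymethoxy)-2-methyl-2H-chromene-6-carbonitrile | COc1ccc(COC[C@@]2(C)C=Cc3cc(C#N)c(OCOC)cc3O2)cc1
F6 | step 10 | 1-[(2R)-2-{[(4-methoxyphenyl)methoxy]methyl}-7-(methoxymethoxy)-2-methyl-2H-chromen-6-yl]ethan-1-imine | COc1ccc(COC[C@@]2(C)C=Cc3cc(C(C)=N)c(OCOC)cc3O2)cc1
F7 | step 10 | 1-[(2R)-2-{[(4-methoxyphenyl)methoxy]methyl}-7-(methoxymethoxy)-2-methyl-2H-chromen-6-yl]ethan-1-one | COc1ccc(COC[C@@]2(C)C=Cc3cc(C(C)=O)c(OCOC)cc3O2)cc1
F8 | step 10 | 1-[(2R)-2-(hydroxymethyl)-7-(methoxymethoxy)-2-methyl-2H-chromen-6-yl]ethan-1-one | OC[C@@]1(C)C=Cc2cc(C(C)=O)c(OCOC)cc2O1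
F9 | step 2 | (2R)-3-[(4-methoxyphenyl)methoxy]-2-methylpropane-1,2-diol | OC[C@](O)(C)COCc1ccc(OC)cc1
F10 | step 2 | (2S)-2-hydroxy-3-[(4-methoxyphenyl)methoxy]-2-methylpropanal | O=C[C@](O)(C)COCc1ccc(OC)cc1
F11 | step 6 | 1-[4-{[(2R)-1-[(4-methoxyphenyl)methoxy]-2-methylbut-3-yn-2-yl]oxy}-2-(methoxymethoxy)phenyl]methanimine | C#C[C@](C)(COCc1ccc(OC)cc1)Oc1ccc(C=N)c(OCOC)c1
F12 | step 6 | 4-{[(2R)-1-[(4-methoxyphenyl)methoxy]-2-methylbut-3-yn-2-yl]oxy}-2-(methoxymethoxy)benzaldehyde | C#C[C@](C)(COCc1ccc(OC)cc1)Oc1ccc(C=O)c(OCOC)c1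
F13 | step 6 | 1-[4-{[(2R)-1-[(4-methoxyphenyl)methoxy]-2-methylbut-3-yn-2-yl]oxy}-2-(methoxymethoxy)phenyl]ethan-1-ol | C#C[C@](C)(COCc1ccc(OC)cc1)Oc1ccc(C(C)O)c(OCOC)c1
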